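**Retrosynthetic overview**
- Labels: C10 is the quaternary carbon, C11=C12 the E-alkene, C13 the allylic methyl centre; the ring is C16 (bears the chain), C17, C18=C19, C20, C21 (gem-dimethyl); C1–C9 is the acyclic half.
- Last bond: C10–C11, by enantioselective Cu-catalysed SN2′ allylic substitution of a C1–C9 allylic phosphate with an (E)-alkenylboronate; this sets C10, the vinyl group and the E-alkene.
- The only ring is formed before fragment union: C16–C21 closure of a tertiary C21 cation onto a (Z)-C16=C17 alkene, then 1,2-hydride shift C18→C17 and loss of H-19. One cascade sets C16, C17 and the ring alkene from a syn-C18/C20-dimethyl precursor.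
- Cyclisation precursor: Wittig union of a C17 methyl ketone (from desymmetrised meso-2,4-dimethylglutaric anhydride) with a C13–C16 ylide from (S)-β-citronellene.
- Acyclic half: two Cu-catalysed asymmetric SN2′ alkylations of tiglyl chloride (C7, then C3), a formaldehyde ene homologation between them, and carboalumination for the E-allylic alcohol.

Assumption: in steps 1, 4, 8 and 16 the antipode of the chiral ligand or alkaloid that gives the configuration drawn is used (both antipodes are available); the sense of induction has to be confirmed on the first intermediate.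

**Step 1**
Reactants: 1 (4-bromobut-1-yn-1-yl)trimethylsilane; 2 (E)-1-chloro-2-methylbut-2-ene
Product: 4 trimethyl[(5R)-5,6-dimethylhept-6-en-1-yn-1-yl]silane, via Grignard reagent 3 (not isolated)
Conditions: Mg, Et2O, 35 °C; then 2, copper thiophene-2-carboxylate Cu(O2CC4H3S) (3 mol%), chiral BINOL-derived phosphoramidite (3.3 mol%), CH2Cl2, −78 °C, slow addition
Reagents that add atoms: none
Why: Cu-catalysed asymmetric allylic alkylation (SN2′) of a 2-substituted allylic chloride with a Grignard reagent; γ-attack creates the C7 stereocentre (R, ligand control) and the 1,1-disubstituted alkene in one step.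

**Step 2**
Reactants: 4 trimethyl[(5R)-5,6-dimethylhept-6-en-1-yn-1-yl]silane
Product: 5 (4R)-4-methyl-3-methylidene-8-(trimethylsilyl)oct-7-yn-1-ol
Conditions: (CH2O)n, Me2AlCl (1.5 equiv), CH2Cl2, 0 → 23 °C
Reagents that add atoms: paraformaldehyde (formaldehyde), C=O
Why: Me2AlCl-promoted carbonyl-ene reaction of formaldehyde with the isopropenyl group; the C–C bond forms at the =CH2 terminus and the hydrogen is taken from the allylic CH3 rather than the hindered tertiary C–H, so the methylidene is regenerated and C7 is untouched.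

**Step 3**
Reactants: 5 (4R)-4-methyl-3-methylidene-8-(trimethylsilyl)oct-7-yn-1-ol
Product: 6 [(5R)-8-bromo-5-methyl-6-methylideneoct-1-yn-1-yl]trimethylsilane
Conditions: CBr4, PPh3, CH2Cl2, 0 °C
Reagents that add atoms: carbon tetrabromide, BrC(Br)(Br)Br
Why: Appel bromination of a primary alcohol under neutral conditions that leave the silylalkyne and the alkene alone.

**Step 4**
Reactants: 6 [(5R)-8-bromo-5-methyl-6-methylideneoct-1-yn-1-yl]trimethylsilane; 2 (E)-1-chloro-2-methylbut-2-ene
Product: 8 trimethyl[(5R,9R)-5,9,10-trimethyl-6-methylideneundec-10-en-1-yn-1-yl]silane, via Grignard reagent 7 (not isolated)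
Conditions: Mg, Et2O, 35 °C; then 2, Cu(O2CC4H3S) (3 mol%), same phosphoramidite (3.3 mol%), CH2Cl2, −78 °C, slow addition
Reagents that add atoms: none
Why: second Cu-catalysed asymmetric SN2′ allylic alkylation with the same ligand antipode, which sets C3 (R) under catalyst control (the C7 centre is four atoms away) and installs the terminal isopropenyl group.

**Step 5**
Reactants: 8 trimethyl[(5R,9R)-5,9,10-trimethyl-6-methylideneundec-10-en-1-yn-1-yl]silane
Product: 9 (5R,9R)-5,9,10-trimethyl-6-methylideneundec-10-en-1-yne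
Conditions: K2CO3 (0.2 equiv), MeOH, 23 °C
Reagents that add atoms: none
Why: base-catalysed methanolysis of the alkynyl C–Si bond (protodesilylation); nothing else in the molecule is base-sensitive.

**Step 6**
Reactants: 9 (5R,9R)-5,9,10-trimethyl-6-methylideneundec-10-en-1-yne
Product: 11 (2E,6R,10R)-3,6,10,11-tetramethyl-7-methylidenedodeca-2,11-dien-1-ol, via alkenyl(dimethyl)alane 10 (not isolated)
Conditions: Me3Al (2.5 equiv), Cp2ZrCl2 (0.25 equiv), CH2Cl2, 0 → 23 °C; then (CH2O)n, 0 → 23 °C
Reagents that add atoms: trimethylaluminium, C[Al](C)C; paraformaldehyde (formaldehyde), C=O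
Why: Negishi Zr-catalysed carboalumination adds Me–Al syn across the terminal alkyne to give the E-alkenylalane, which is hydroxymethylated by formaldehyde; the 1,1-disubstituted alkenes do not react under these conditions.

**Step 7**
Reactants: 11 (2E,6R,10R)-3,6,10,11-tetramethyl-7-methylidenedodeca-2,11-dien-1-ol
Product: 12 diethyl (2E,6R,10R)-3,6,10,11-tetramethyl-7-methylidenedodeca-2,11-dien-1-yl phosphate
Conditions: (EtO)2P(O)Cl, pyridine, DMAP (cat.), CH2Cl2, 0 °C
Reagents that add atoms: diethyl chlorophosphate, CCOP(Cl)(=O)OCC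
Why: O-phosphorylation of the primary allylic alcohol gives the leaving group needed for the Cu-catalysed allylic substitution.

**Step 8**
Reactants: 13 meso-2,4-dimethylglutaric anhydride (cis-3,5-dimethyloxane-2,6-dione)
Product: 14 (2S,4R)-5-methoxy-2,4-dimethyl-5-oxopentanoic acid
Conditions: quinine (1.1 equiv), MeOH (3 equiv), toluene, −55 °C
Reagents that add atoms: methanol, CO
Why: cinchona-alkaloid-mediated desymmetrising methanolysis of the meso anhydride; this fixes the absolute sense of the syn-dimethyl pair (future C18 and C20) in one step.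

**Step 9**
Reactants: 14 (2S,4R)-5-methoxy-2,4-dimethyl-5-oxopentanoic acid
Product: 17 (3S,5R)-3,5,6-trimethyl-6-[(trimethylsilyl)oxy]heptan-2-one, via trilithium triolate 15 (not isolated), via tris(trimethylsilyl) ether 16 (not isolated)
Conditions: MeLi (4.5 equiv), Et2O/THF, −78 → 0 °C; Me3SiCl (8 equiv), 0 °C; pH 7 aqueous work-up
Reagents that add atoms: methyllithium, [Li]C; chlorotrimethylsilane, C[Si](C)(C)Cl
Why: organolithium addition in which the ester takes two methyls (tertiary alkoxide) while the lithium carboxylate takes one and stops at the gem-diolate; silylation before work-up releases the methyl ketone and leaves the tertiary alcohol as its silyl ether.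

**Step 10**
Reactants: 18 (S)-β-citronellene ((3S)-3,7-dimethylocta-1,6-diene)
Product: 20 (4S)-4-methylhex-5-en-1-ol, via ozonide 19 (not isolated)
Conditions: O3 (1.0 equiv), CH2Cl2, −78 °C; then NaBH4, MeOH, −78 → 20 °C
Reagents that add atoms: ozone, [O-][O+]=O
Why: chemoselective ozonolysis of the electron-rich trisubstituted alkene in the presence of the vinyl group, with reductive work-up; the C13 stereocentre comes from the chiral pool.

**Step 11**
Reactants: 20 (4S)-4-methylhex-5-en-1-ol
Product: 21 (3S)-6-iodo-3-methylhex-1-ene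
Conditions: I2, PPh3, imidazole, CH2Cl2, 0 → 23 °C
Reagents that add atoms: iodine, II
Why: Appel-type iodination of a primary alcohol.

**Step 12**
Reactants: 21 (3S)-6-iodo-3-methylhex-1-ene
Product: 22 [(4S)-4-methylhex-5-en-1-yl]triphenylphosphonium iodide
Conditions: PPh3, MeCN, 80 °C
Reagents that add atoms: triphenylphosphine, c1ccc(cc1)P(c1ccccc1)c1ccccc1
Why: SN2 quaternisation of triphenylphosphine by a primary iodide.

**Step 13**
Reactants: 22 [(4S)-4-methylhex-5-en-1-yl]triphenylphosphonium iodide; 17 (3S,5R)-3,5,6-trimethyl-6-[(trimethylsilyl)oxy]heptan-2-one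
Product: 24 trimethyl{[(3R,5S,6Z,10S)-2,3,5,6,10-pentamethyldodeca-6,11-dien-2-yl]oxy}silane, via phosphorus ylide 23 (not isolated)
Conditions: KN(SiMe3)2, THF, 0 °C; then 17, −78 → 23 °C; minor E isomer removed on AgNO3-impregnated silica
Reagents that add atoms: none
Why: salt-free Wittig reaction of a non-stabilised ylide with an α-branched methyl ketone, which under kinetic control places the ylide substituent cis to the larger (branched) ketone substituent and so gives the Z-trisubstituted alkene (selectivity expected to be moderate, about 5:1).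

**Step 14**
Reactants: 24 trimethyl{[(3R,5S,6Z,10S)-2,3,5,6,10-pentamethyldodeca-6,11-dien-2-yl]oxy}silane
Product: 28 (3R,5R,6R)-1,3,4,4,6-pentamethyl-5-[(3S)-3-methylpent-4-en-1-yl]cyclohex-1-ene, via tertiary C21 cation 25 (not isolated), via cyclohexyl C17 cation 26 (not isolated), via hydride-shifted C18 cation 27 (not isolated)
Conditions: Me3SiOTf (1.2 equiv), 2,6-di-tert-butyl-4-methylpyridine (1.5 equiv), CH2Cl2, −78 → −20 °C
Reagents that add atoms: none
Why: Proposed new method: Me3SiOTf silylates the tertiary silyl ether, which ionises (as tert-butyl ethers do) to the C21 cation; this closes the C16–C21 bond through the chair that keeps the syn C18/C20 methyls equatorial and so puts the Z-alkene substituent (the side chain) axial, trans to C20–Me; the axial C18–H then shifts suprafacially to C17 (C17–Me trans to the chain), and the C18 cation loses the unhindered H-19 to the hindered base, as in kinetic α-ionone/α-irone-type closures; the closest known reaction type is the Lewis-acid cation–olefin (polyene) cyclisation with 1,2-hydride shift and E1 termination, and C20 is either retained or, if the open cation equilibrates by hydride shift, reset to the same equatorial outcome.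

**Step 15**
Reactants: 28 (3R,5R,6R)-1,3,4,4,6-pentamethyl-5-[(3S)-3-methylpent-4-en-1-yl]cyclohex-1-ene
Product: 29 4,4,5,5-tetramethyl-2-{(1E,3S)-3-methyl-5-[(1R,2R,5R)-2,3,5,6,6-pentamethylcyclohex-3-en-1-yl]pent-1-en-1-yl}-1,3,2-dioxaborolane
Conditions: vinylboronic acid pinacol ester (3 equiv), second-generation Hoveyda–Grubbs catalyst (5 mol%), CH2Cl2, 40 °C
Reagents that add atoms: vinylboronic acid pinacol ester, C=CB1OC(C)(C)C(C)(C)O1
Why: olefin cross-metathesis of the terminal vinyl group with vinyl–B(pin) gives the E-alkenylboronate; the hindered trisubstituted ring alkene does not take part.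

**Step 16**
Reactants: 12 diethyl (2E,6R,10R)-3,6,10,11-tetramethyl-7-methylidenedodeca-2,11-dien-1-yl phosphate; 29 4,4,5,5-tetramethyl-2-{(1E,3S)-3-methyl-5-[(1R,2R,5R)-2,3,5,6,6-pentamethylcyclohex-3-en-1-yl]pent-1-en-1-yl}-1,3,2-dioxaborolane
Product: 30 (3R,7R,10S,11E,13S)-10-ethenyl-2,3,7,10,13-pentamethyl-6-methylidene-15-[(1R,2R,5R)-2,3,5,6,6-pentamethylcyclohex-3-en-1-yl]pentadeca-1,11-diene
Conditions: CuCl (5 mol%), chiral sulfonate-bearing imidazolinium salt (N-heterocyclic carbene precursor, 5.5 mol%), NaOMe (1.5 equiv), THF, 60 °C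
Reagents that add atoms: none
Why: N-heterocyclic-carbene–copper-catalysed enantioselective allylic substitution; the methoxide-activated alkenylboronate transmetallates to copper with retention of E geometry and adds SN2′ to the E-trisubstituted allylic phosphate, creating the C10 quaternary centre (S, catalyst control) together with the vinyl group.

**Compound list**
1 | (4-bromobut-1-yn-1-yl)trimethylsilane | C[Si](C)(C)C#CCCBr | starting material
2 | (E)-1-chloro-2-methylbut-2-ene | C/C=C(\C)CCl | starting material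
3 | Grignard reagent [4-(trimethylsilyl)but-3-yn-1-yl]magnesium bromide | C[Si](C)(C)C#CCC[Mg]Br | intermediate
4 | trimethyl[(5R)-5,6-dimethylhept-6-en-1-yn-1-yl]silane | C[Si](C)(C)C#CCC[C@@H](C)C(=C)C | intermediate
5 | (4R)-4-methyl-3-methylidene-8-(trimethylsilyl)oct-7-yn-1-ol | C[Si](C)(C)C#CCC[C@@H](C)C(=C)CCO | intermediate
6 | [(5R)-8-bromo-5-methyl-6-methylideneoct-1-yn-1-yl]trimethylsilane | C[Si](C)(C)C#CCC[C@@H](C)C(=C)CCBr | intermediate
7 | Grignard reagent [(4R)-4-methyl-3-methylidene-8-(trimethylsilyl)oct-7-yn-1-yl]magnesium bromide | C[Si](C)(C)C#CCC[C@@H](C)C(=C)CC[Mg]Br | intermediate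
8 | trimethyl[(5R,9R)-5,9,10-trimethyl-6-methylideneundec-10-en-1-yn-1-yl]silane | C[Si](C)(C)C#CCC[C@@H](C)C(=C)CC[C@@H](C)C(=C)C | intermediate
9 | (5R,9R)-5,9,10-trimethyl-6-methylideneundec-10-en-1-yne | C#CCC[C@@H](C)C(=C)CC[C@@H](C)C(=C)C | intermediate
10 | alkenyl(dimethyl)alane: dimethyl[(1E,5R,9R)-2,5,9,10-tetramethyl-6-methylideneundeca-1,10-dien-1-yl]alumane | C[Al](C)/C=C(C)/CC[C@@H](C)C(=C)CC[C@@H](C)C(=C)C | intermediate
11 | (2E,6R,10R)-3,6,10,11-tetramethyl-7-methylidenedodeca-2,11-dien-1-ol | OC/C=C(C)/CC[C@@H](C)C(=C)CC[C@@H](C)C(=C)C | intermediate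
12 | diethyl (2E,6R,10R)-3,6,10,11-tetramethyl-7-methylidenedodeca-2,11-dien-1-yl phosphate | CCOP(=O)(OCC)OC/C=C(C)/CC[C@@H](C)C(=C)CC[C@@H](C)C(=C)C | intermediate
13 | meso-2,4-dimethylglutaric anhydride (cis-3,5-dimethyloxane-2,6-dione) | C[C@H]1C[C@@H](C)C(=O)OC1=O | starting material
14 | (2S,4R)-5-methoxy-2,4-dimethyl-5-oxopentanoic acid | COC(=O)[C@H](C)C[C@H](C)C(O)=O | intermediate
15 | trilithium triolate: trilithium (3S,5R)-3,5,6-trimethylheptane-2,2,6-triolate | [Li]OC(C)(C)[C@H](C)C[C@H](C)C(C)(O[Li])O[Li] | intermediate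
16 | tris(trimethylsilyl) ether: (3S,5R)-3,5,6-trimethyl-2,2,6-tris[(trimethylsilyl)oxy]heptane | C[Si](C)(C)OC(C)(C)[C@H](C)C[C@H](C)C(C)(O[Si](C)(C)C)O[Si](C)(C)C | intermediate
17 | (3S,5R)-3,5,6-trimethyl-6-[(trimethylsilyl)oxy]heptan-2-one | C[Si](C)(C)OC(C)(C)[C@H](C)C[C@H](C)C(C)=O | intermediate
18 | (S)-β-citronellene, (3S)-3,7-dimethylocta-1,6-diene | C=C[C@@H](C)CCC=C(C)C | starting material
19 | ozonide: 3,3-dimethyl-5-[(3S)-3-methylpent-4-en-1-yl]-1,2,4-trioxolane (both epimers at the ring CH) | C=C[C@@H](C)CCC1OOC(C)(C)O1 | intermediate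
20 | (4S)-4-methylhex-5-en-1-ol | C=C[C@@H](C)CCCO | intermediate
21 | (3S)-6-iodo-3-methylhex-1-ene | C=C[C@@H](C)CCCI | intermediate
22 | [(4S)-4-methylhex-5-en-1-yl]triphenylphosphonium iodide | C=C[C@@H](C)CCC[P+](c1ccccc1)(c1ccccc1)c1ccccc1.[I-] | intermediate
23 | phosphorus ylide: [(4S)-4-methylhex-5-en-1-ylidene]triphenyl-λ5-phosphane | C=C[C@@H](C)CCC=P(c1ccccc1)(c1ccccc1)c1ccccc1 | intermediate
24 | trimethyl{[(3R,5S,6Z,10S)-2,3,5,6,10-pentamethyldodeca-6,11-dien-2-yl]oxy}silane | C[Si](C)(C)OC(C)(C)[C@H](C)C[C@H](C)/C(C)=C\CC[C@H](C)C=C | intermediate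
25 | tertiary C21 cation: (3R,5S,6Z,10S)-2,3,5,6,10-pentamethyldodeca-6,11-dien-2-ylium triflate | C[C+](C)[C@H](C)C[C@H](C)/C(C)=C\CC[C@H](C)C=C.[O-]S(=O)(=O)C(F)(F)F | intermediate
26 | cyclohexyl C17 cation: ring closed C16–C21, charge at C17, side chain axial at C16, C18 and C20 methyls equatorial, triflate ion pair | C=C[C@@H](C)CC[C@@H]1[C+](C)[C@@H](C)C[C@@H](C)C1(C)C.[O-]S(=O)(=O)C(F)(F)F | intermediate
27 | hydride-shifted C18 cation: charge at C18, C17–H on the face of the side chain, C17–Me trans to it, triflate ion pair | C=C[C@@H](C)CC[C@@H]1[C@@H](C)[C+](C)C[C@@H](C)C1(C)C.[O-]S(=O)(=O)C(F)(F)F | intermediate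
28 | (3R,5R,6R)-1,3,4,4,6-pentamethyl-5-[(3S)-3-methylpent-4-en-1-yl]cyclohex-1-ene | C=C[C@@H](C)CC[C@@H]1[C@@H](C)C(C)=C[C@@H](C)C1(C)C | intermediate
29 | 4,4,5,5-tetramethyl-2-{(1E,3S)-3-methyl-5-[(1R,2R,5R)-2,3,5,6,6-pentamethylcyclohex-3-en-1-yl]pent-1-en-1-yl}-1,3,2-dioxaborolane | CC1(C)OB(/C=C/[C@@H](C)CC[C@@H]2[C@@H](C)C(C)=C[C@@H](C)C2(C)C)OC1(C)C | intermediate
30 | (3R,7R,10S,11E,13S)-10-ethenyl-2,3,7,10,13-pentamethyl-6-methylidene-15-[(1R,2R,5R)-2,3,5,6,6-pentamethylcyclohex-3-en-1-yl]pentadeca-1,11-diene | C=C[C@@](C)(/C=C/[C@@H](C)CC[C@@H]1[C@@H](C)C(C)=C[C@@H](C)C1(C)C)CC[C@@H](C)C(=C)CC[C@@H](C)C(=C)C | target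

**Totals**
Total step count: 16.
Longest linear sequence: 8 steps (steps 1–7, then step 16). The other arm is 7 steps (steps 10–16); steps 8–9 feed into step 13.

**Steps most likely to fail, with fallbacks**

Step 14 (cascade cyclisation). The risks are proton loss from the open C21 cation before ring closure, and loss of the wrong proton at the end (tetrasubstituted C17=C18 or exocyclic alkene instead of C18=C19). The fallback sets out from 24 and returns at 28. The silyl ether is cleaved (K2CO3, MeOH, 40 °C) to (3R,5S,6Z,10S)-2,3,5,6,10-pentamethyldodeca-6,11-dien-2-ol F3. This is dehydrated (Burgess reagent, benzene, 50 °C) to (3R,5S,6Z,10S)-2,3,5,6,10-pentamethyldodeca-1,6,11-triene F4; the minor tetrasubstituted regioisomer leads to the same C21 cation and need not be removed. The ring closure is then started by protonation of the isopropenyl group inside a confined chiral imidodiphosphorimidate Brønsted acid (5 mol%) in hexafluoroisopropanol/CHCl3 at −20 °C. Here the catalyst anion, held next to the cation, acts as the base instead of a free pyridine, so the site of the final deprotonation is chosen by the catalyst pocket and can be tuned through the catalyst.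

Step 13 (Z-selective Wittig). The risks are modest Z:E ratio and enolisation of the hindered ketone. The fallback sets out from 22 and returns at 24. Alkaline hydrolysis of the salt (NaOH, H2O/EtOH, reflux) gives [(4S)-4-methylhex-5-en-1-yl]diphenylphosphine oxide F1. Lithiation (n-BuLi, THF, −78 °C) and addition to ketone 17 gives β-hydroxy phosphine oxides. The diastereomer (3R,5S,6S,7R,10S)-7-(diphenylphosphoryl)-2,3,5,6,10-pentamethyl-2-[(trimethylsilyl)oxy]dodec-11-en-6-ol F2 is separated by chromatography and eliminated syn-stereospecifically (NaH, DMF, 50 °C) to give 24 as the pure Z isomer (Horner–Wittig). The other diastereomer is returned to ketone and phosphine oxide by base-induced retro-addition and recycled.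

Step 16 (quaternary centre by allylic substitution with an alkenylboronate). The risks are low conversion with the hindered α-branched alkenyl group and insufficient enantiocontrol. The fallback sets out from 11 and 29 and returns at 30. Sharpless epoxidation of 11 (Ti(OiPr)4, D-(−)-diethyl tartrate, t-BuOOH, CH2Cl2, −20 °C) gives [(2R,3R)-3-methyl-3-[(3R,7R)-3,7,8-trimethyl-4-methylidenenon-8-en-1-yl]oxiran-2-yl]methanol F5. Iododeboronation of 29 (NaOH, then I2, THF, 0 °C) gives (3R,5R,6R)-5-[(3S,4E)-5-iodo-3-methylpent-4-en-1-yl]-1,3,4,4,6-pentamethylcyclohex-1-ene F6. Halogen–lithium exchange (t-BuLi, Et2O, −78 °C) and Me2AlCl give dimethyl{(1E,3S)-3-methyl-5-[(1R,2R,5R)-2,3,5,6,6-pentamethylcyclohex-3-en-1-yl]pent-1-en-1-yl}alumane F7, which is used without isolation. It opens the epoxy alcohol at the tertiary C3 with inversion (hexane/CH2Cl2, 0 °C) to (2S,3R,6R,10R)-3,6,10,11-tetramethyl-7-methylidene-3-{(1E,3S)-3-methyl-5-[(1R,2R,5R)-2,3,5,6,6-pentamethylcyclohex-3-en-1-yl]pent-1-en-1-yl}dodec-11-ene-1,2-diol F8, which already carries the C10 quaternary centre. Deoxygenation of the 1,2-diol to the vinyl group (PPh3, imidazole, I2, toluene, 80 °C) gives 30. The quaternary centre is then set by substrate-controlled epoxide opening rather than by a catalyst.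

**Further compounds**
F1 | step 13 | [(4S)-4-methylhex-5-en-1-yl]diphenylphosphine oxide | C=C[C@@H](C)CCCP(=O)(c1ccccc1)c1ccccc1
F2 | step 13 | (3R,5S,6S,7R,10S)-7-(diphenylphosphoryl)-2,3,5,6,10-pentamethyl-2-[(trimethylsilyl)oxy]dodec-11-en-6-ol | C[Si](C)(C)OC(C)(C)[C@H](C)C[C@H](C)[C@](C)(O)[C@@H](CC[C@H](C)C=C)P(=O)(c1ccccc1)c1ccccc1
F3 | step 14 | (3R,5S,6Z,10S)-2,3,5,6,10-pentamethyldodeca-6,11-dien-2-ol | CC(C)(O)[C@H](C)C[C@H](C)/C(C)=C\CC[C@H](C)C=C
F4 | step 14 | (3R,5S,6Z,10S)-2,3,5,6,10-pentamethyldodeca-1,6,11-triene | C=C(C)[C@H](C)C[C@H](C)/C(C)=C\CC[C@H](C)C=C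
F5 | step 16 | [(2R,3R)-3-methyl-3-[(3R,7R)-3,7,8-trimethyl-4-methylidenenon-8-en-1-yl]oxiran-2-yl]methanol | OC[C@H]1O[C@]1(C)CC[C@@H](C)C(=C)CC[C@@H](C)C(=C)C
F6 | step 16 | (3R,5R,6R)-5-[(3S,4E)-5-iodo-3-methylpent-4-en-1-yl]-1,3,4,4,6-pentamethylcyclohex-1-ene | I/C=C/[C@@H](C)CC[C@@H]1[C@@H](C)C(C)=C[C@@H](C)C1(C)C
F7 | step 16 | dimethyl{(1E,3S)-3-methyl-5-[(1R,2R,5R)-2,3,5,6,6-pentamethylcyclohex-3-en-1-yl]pent-1-en-1-yl}alumane | C[Al](C)/C=C/[C@@H](C)CC[C@@H]1[C@@H](C)C(C)=C[C@@H](C)C1(C)C
F8 | step 16 | (2S,3R,6R,10R)-3,6,10,11-tetramethyl-7-methylidene-3-{(1E,3S)-3-methyl-5-[(1R,2R,5R)-2,3,5,6,6-pentamethylcyclohex-3-en-1-yl]pent-1-en-1-yl}dodec-11-ene-1,2-diol | OC[C@@H](O)[C@@](C)(/C=C/[C@@H](C)CC[C@@H]1[C@@H](C)C(C)=C[C@@H](C)C1(C)C)CC[C@@H](C)C(=C)CC[C@@H](C)C(=C)C
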